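**Retrosynthetic overview**

1. Target 25 is a 5-hydroxy-2,3,6,7-tetrahydrobenzofuran-4(5H)-one (cyclohexenone ring fused to the dihydrofuran ring O1–C2–C3–C3a=C7a) carrying an oxidised farnesane chain at C2. Primed locants: C1′ = ring C3, C2′ = ring C2, C3′ = carbinol next to the ring, C6′/C7′ = vicinal diol, C10′=C11′ = alkene.
2. End game: acetonide hydrolysis ⇐ reagent-controlled α′-hydroxylation at C5 ⇐ closure of the dihydrofuran ring by reductive alkylation of cyclohexane-1,3-dione with a cis-2′,3′-epoxy aldehyde and 5-exo epoxide opening ⇐ Sharpless epoxidation of a Z-allylic alcohol. The dihydrofuran is the only ring closed; the carbocycle is bought.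
3. Key disconnection: the C6′–C7′ bond of the diol, made by lithiation–borylation between the (S)-α-silyloxy boronic ester 9 (C1′–C6′, from nerol) and the lithiated (S)-benzoate 3 of enzymatically reduced sulcatone (C7′–C12′). One operation should assemble the C15 chain and both diol stereocentres.
4. Enabling feature: C6′ (secondary) and C7′ (tertiary, methyl and homoprenyl) are neighbours and each carries its own oxygen. Both natively electrophilic carbinol carbons can therefore be polarity-reversed: C7′ as an α-oxy carbenoid whose oxygen leaves and is returned from boron, C6′ as an α-oxy alkylboron whose oxygen stays.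

Key step: step 6

Assumption: the ligand hand in step 5 and the oxaziridine hand in step 12 are those expected by analogy with simpler substrates; the route requires (S) at the boron-bearing carbon of 9 and (R) at C5 of 24, and the antipodal ligand or reagent is the direct correction if the sense of induction is opposite.

**Route**

Step 1
Reactants: 1 6-methylhept-5-en-2-one (sulcatone)
Product: 2 (R)-6-methylhept-5-en-2-ol
Conditions: (R)-selective NADP-dependent alcohol dehydrogenase (ketoreductase class, Lactobacillus brevis type), NADP+ (cat.), iPrOH, phosphate buffer pH 7, MgCl2, 30 °C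
Reagents that add atoms: none
Why: Enzymatic asymmetric ketone reduction with isopropanol-coupled cofactor recycling; the anti-Prelog enzyme distinguishes methyl from the homoprenyl chain, which small hydride reagents do poorly, and sets the carbinol carbon as (R).

Step 2
Reactants: 2 (R)-6-methylhept-5-en-2-ol
Product: 3 (S)-6-methylhept-5-en-2-yl 2,4,6-triisopropylbenzoate
Conditions: 2,4,6-triisopropylbenzoic acid, PPh3, DIAD, THF, 0 °C → r.t.
Reagents that add atoms: 2,4,6-triisopropylbenzoic acid, CC(C)c1cc(C(C)C)c(C(=O)O)c(C(C)C)c1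
Why: Mitsunobu esterification; SN2 displacement by the hindered carboxylate inverts the carbinol centre to (S) and installs the benzoate that directs α-lithiation.

Step 3
Reactants: 4 nerol
Product: 5 neryl tert-butyldiphenylsilyl ether
Conditions: tBuPh2SiCl, imidazole, CH2Cl2, 0 °C → r.t.
Reagents that add atoms: tert-butyldiphenylsilyl chloride, CC(C)(C)[Si](Cl)(c1ccccc1)c1ccccc1
Why: Standard silylation of a primary allylic alcohol; the ether tolerates peracid, periodic acid and organolithium chemistry, and no stereocentre is formed.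

Step 4
Reactants: 5 neryl tert-butyldiphenylsilyl ether
Product: 7 (4Z)-6-[(tert-butyldiphenylsilyl)oxy]-4-methylhex-4-enal, via terminal epoxide 6 (not isolated)
Conditions: mCPBA, CH2Cl2, −20 °C; then H5IO6, THF/H2O, 0 °C
Reagents that add atoms: 3-chloroperbenzoic acid, OOC(=O)c1cccc(Cl)c1
Why: Regioselective peracid epoxidation of the more electron-rich distal alkene (the 2,3-alkene is deactivated by the allylic oxygen), then periodic acid hydrolysis and glycol cleavage; the Z-alkene is untouched and no stereocentre remains.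

Step 5
Reactants: 7 (4Z)-6-[(tert-butyldiphenylsilyl)oxy]-4-methylhex-4-enal
Product: 9 (S)-α-(triethylsilyloxy)alkyl neopentyl glycol boronic ester, via hydroxy boronate 8 (not isolated)
Conditions: CuCl (5 mol%), (R)-DTBM-SEGPHOS (5 mol%), KOtBu (10 mol%), bis(neopentyl glycolato)diboron, MeOH (2 equiv), THF, 30 °C; then Et3SiCl, imidazole, 0 °C
Reagents that add atoms: bis(neopentyl glycolato)diboron, CC1(C)COB(OC1)B1OCC(C)(C)CO1; triethylsilyl chloride, CC[Si](Cl)(CC)CC
Why: Enantioselective nucleophilic borylation of an aliphatic aldehyde by a chiral bisphosphine complex of monovalent copper (boryl–copper 1,2-addition, methanolysis) with in-situ O-silylation; the ligand selects the aldehyde face and sets the boron-bearing carbon as (S), and the neopentyl glycol diboron is used so that the ester has the low steric demand step 6 needs.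

Step 6
Reactants: 3 (S)-6-methylhept-5-en-2-yl 2,4,6-triisopropylbenzoate, 9 (S)-α-(triethylsilyloxy)alkyl neopentyl glycol boronic ester
Product: 13 (2Z,6R,7S)-1-[(tert-butyldiphenylsilyl)oxy]-3,7,11-trimethyl-6-[(triethylsilyl)oxy]dodeca-2,10-dien-7-ol, via lithiated benzoate 10 (not isolated), via lithium boronate complex 11 (not isolated), via tertiary boronic ester 12 (not isolated)
Conditions: 3 (1.3 equiv), sBuLi, TMEDA, cyclopentyl methyl ether, −60 °C; add 9, −60 °C → 40 °C; then NaOH, H2O2, THF/H2O, 0 °C → r.t.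
Reagents that add atoms: hydrogen peroxide, OO
Why: Proposed new method: directed α-lithiation of 3 gives the configurationally stable tertiary α-oxy organolithium 10, which adds to the boron of 9 with retention to form boronate complex 11; an anti-periplanar 1,2-shift of the α-silyloxyalkyl group from boron to C7′ expels the triisopropylbenzoate and forges the C6′–C7′ bond, and peroxide oxidation replaces boron by hydroxyl. The closest known reaction types are the lithiation–borylation of secondary dialkyl triisopropylbenzoates with neopentyl glycol boronic esters and the Matteson-type migration of α-alkoxyalkyl groups in boronate complexes; their combination into a vicinal-diol synthesis is the untested part. No ring is closed. C7′ is controlled stereospecifically by the enzyme-derived carbinol centre of 3 (retention on lithiation and borylation, inversion in the shift, retention on oxidation, net (S)), and C6′ by the copper-set centre of 9, which migrates with retention to give (R). The step needs ate-complex formation to outrun decomposition of 10 and carbon rather than ring-oxygen migration; the small, Lewis-acidic neopentyl glycol ester, the good benzoate leaving group and the single leaving group in 11 (the C6′ oxygen is a silyl ether) are meant to secure this.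

Step 7
Reactants: 13 (2Z,6R,7S)-1-[(tert-butyldiphenylsilyl)oxy]-3,7,11-trimethyl-6-[(triethylsilyl)oxy]dodeca-2,10-dien-7-ol
Product: 15 6′,7′-acetonide silyl ether, via diol 14 (not isolated)
Conditions: 2,2-dimethoxypropane, camphorsulfonic acid (cat.), MeOH (3 equiv), CH2Cl2, 0 °C → r.t.
Reagents that add atoms: 2,2-dimethoxypropane, COC(C)(C)OC
Why: Acid-catalysed methanolysis of the triethylsilyl ether and ketalisation of the freed 1,2-diol (acetonide formation); the primary tert-butyldiphenylsilyl ether survives and no stereocentre changes.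

Step 8
Reactants: 15 6′,7′-acetonide silyl ether
Product: 16 (2Z)-allylic alcohol acetonide
Conditions: Bu4NF, THF, 0 °C → r.t.
Reagents that add atoms: none
Why: Fluoride desilylation of the silyl ether; acetonide and alkenes are inert.

Step 9
Reactants: 16 (2Z)-allylic alcohol acetonide
Product: 17 (2′R,3′S)-cis-epoxy alcohol
Conditions: Ti(OiPr)4 (10 mol%), D-(−)-diisopropyl tartrate (12 mol%), tBuOOH, 4 Å molecular sieves, CH2Cl2, −20 °C
Reagents that add atoms: tert-butyl hydroperoxide, CC(C)(C)OO
Why: Sharpless asymmetric epoxidation; it is hydroxyl-directed, so only the allylic alkene reacts and the distal trisubstituted alkene is spared, and the D-(−)-tartrate complex delivers oxygen to the face that gives the cis-(2′R,3′S)-epoxide, setting C2′ and C3′ under reagent control.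

Step 10
Reactants: 17 (2′R,3′S)-cis-epoxy alcohol
Product: 18 cis-epoxy aldehyde
Conditions: TEMPO (10 mol%), PhI(OAc)2, CH2Cl2, r.t.
Reagents that add atoms: none
Why: Nitroxyl-catalysed oxidation of a primary alcohol to the aldehyde under near-neutral conditions that leave epoxide, acetonide and alkene untouched; the epoxide carbon next to the carbonyl does not enolise readily, so C2′ is kept.

Step 11
Reactants: 18 cis-epoxy aldehyde, 19 cyclohexane-1,3-dione
Product: 22 (2S)-2-[(2S)-2-hydroxy-4-(dioxolanyl)butan-2-yl]-2,3,6,7-tetrahydrobenzofuran-4(5H)-one, via alkylidene dione 20 (not isolated), via epoxy dione 21 (not isolated)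
Conditions: L-proline (10 mol%), Hantzsch ester (diethyl 2,6-dimethyl-1,4-dihydropyridine-3,5-dicarboxylate), CH2Cl2, r.t.; then Et3N, r.t.
Reagents that add atoms: none
Why: Organocatalytic three-component reductive alkylation (Knoevenagel condensation, then Hantzsch-ester conjugate reduction of the alkylidene dione) gives the C-alkylated dione, whose enolate oxygen opens the epoxide 5-exo-tet at the secondary carbon C2′ with inversion (base favours the less substituted carbon); this closes the dihydrofuran ring with C2′ (S), unveils the C3′ tertiary alcohol with retained configuration, and the symmetric dione allows only one regioisomer.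

Step 12
Reactants: 22 (2S)-2-[(2S)-2-hydroxy-4-(dioxolanyl)butan-2-yl]-2,3,6,7-tetrahydrobenzofuran-4(5H)-one
Product: 24 (2S,5R)-5-hydroxy acetonide, via dilithium enolate 23 (not isolated)
Conditions: LiN(iPr)2 (2.3 equiv), THF, −78 °C; (+)-(2R,8aS)-(camphorylsulfonyl)oxaziridine, −78 °C; aq. NH4Cl
Reagents that add atoms: (+)-(2R,8aS)-(camphorylsulfonyl)oxaziridine, CC1(C)[C@@H]2CC[C@]13CS(=O)(=O)N4O[C@@]34C2
Why: Kinetic α′-deprotonation of the vinylogous ester (Stork–Danheiser regiochemistry, after the C3′ alkoxide has formed) and electrophilic enolate hydroxylation with a chiral N-sulfonyloxaziridine; C5 is set by reagent control through the camphor skeleton, and the isolated alkene is not epoxidised by this oxidant.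

Step 13
Reactants: 24 (2S,5R)-5-hydroxy acetonide
Product: 25 CNP0125453.2
Conditions: AcOH/H2O (4:1), 40 °C
Reagents that add atoms: none
Why: Mild acid-catalysed acetonide hydrolysis; the vinylogous ester, the acyloin, the tertiary alcohols and the trisubstituted alkene should tolerate warm aqueous acetic acid, and no stereocentre is touched.

**Compound list**

1 | 6-methylhept-5-en-2-one (sulcatone) | CC(=O)CCC=C(C)C | starting material
2 | (R)-6-methylhept-5-en-2-ol | C[C@@H](O)CCC=C(C)C | intermediate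
3 | (S)-6-methylhept-5-en-2-yl 2,4,6-triisopropylbenzoate | C[C@H](OC(=O)c1c(C(C)C)cc(C(C)C)cc1C(C)C)CCC=C(C)C | intermediate
4 | nerol, (2Z)-3,7-dimethylocta-2,6-dien-1-ol | CC(C)=CCC/C(C)=C\CO | starting material
5 | tert-butyl{[(2Z)-3,7-dimethylocta-2,6-dien-1-yl]oxy}diphenylsilane | CC(C)=CCC/C(C)=C\CO[Si](c1ccccc1)(c1ccccc1)C(C)(C)C | intermediate
6 | tert-butyl{[(2Z)-5-(3,3-dimethyloxiran-2-yl)-3-methylpent-2-en-1-yl]oxy}diphenylsilane (racemic at the oxirane CH) | CC1(C)OC1CC/C(C)=C\CO[Si](c1ccccc1)(c1ccccc1)C(C)(C)C | intermediate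
7 | (4Z)-6-[(tert-butyldiphenylsilyl)oxy]-4-methylhex-4-enal | O=CCC/C(C)=C\CO[Si](c1ccccc1)(c1ccccc1)C(C)(C)C | intermediate
8 | (1S,4Z)-6-[(tert-butyldiphenylsilyl)oxy]-1-(5,5-dimethyl-1,3,2-dioxaborinan-2-yl)-4-methylhex-4-en-1-ol | O[C@@H](B1OCC(C)(C)CO1)CC/C(C)=C\CO[Si](c1ccccc1)(c1ccccc1)C(C)(C)C | intermediate
9 | 2-{(1S,4Z)-6-[(tert-butyldiphenylsilyl)oxy]-4-methyl-1-[(triethylsilyl)oxy]hex-4-en-1-yl}-5,5-dimethyl-1,3,2-dioxaborinane | CC[Si](CC)(CC)O[C@@H](B1OCC(C)(C)CO1)CC/C(C)=C\CO[Si](c1ccccc1)(c1ccccc1)C(C)(C)C | intermediate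
10 | (S)-2-lithio-6-methylhept-5-en-2-yl 2,4,6-triisopropylbenzoate | [Li][C@@](C)(OC(=O)c1c(C(C)C)cc(C(C)C)cc1C(C)C)CCC=C(C)C | intermediate
11 | lithium boronate complex: boron of 9 also bonded to C7′ of 10, which still carries the benzoate (C6′ S, C7′ S) | [Li+].CC(C)=CCC[C@](C)(OC(=O)c1c(C(C)C)cc(C(C)C)cc1C(C)C)[B-]1(OCC(C)(C)CO1)[C@H](O[Si](CC)(CC)CC)CC/C(C)=C\CO[Si](c1ccccc1)(c1ccccc1)C(C)(C)C | intermediate
12 | 2-{(2Z,6R,7R)-1-[(tert-butyldiphenylsilyl)oxy]-3,7,11-trimethyl-6-[(triethylsilyl)oxy]dodeca-2,10-dien-7-yl}-5,5-dimethyl-1,3,2-dioxaborinane (boron sits where the C7′ hydroxyl of 13 will be) | CC(C)=CCC[C@](C)(B1OCC(C)(C)CO1)[C@H](O[Si](CC)(CC)CC)CC/C(C)=C\CO[Si](c1ccccc1)(c1ccccc1)C(C)(C)C | intermediate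
13 | (2Z,6R,7S)-1-[(tert-butyldiphenylsilyl)oxy]-3,7,11-trimethyl-6-[(triethylsilyl)oxy]dodeca-2,10-dien-7-ol | CC(C)=CCC[C@](C)(O)[C@H](O[Si](CC)(CC)CC)CC/C(C)=C\CO[Si](c1ccccc1)(c1ccccc1)C(C)(C)C | intermediate
14 | (2Z,6R,7S)-1-[(tert-butyldiphenylsilyl)oxy]-3,7,11-trimethyldodeca-2,10-diene-6,7-diol | CC(C)=CCC[C@](C)(O)[C@H](O)CC/C(C)=C\CO[Si](c1ccccc1)(c1ccccc1)C(C)(C)C | intermediate
15 | tert-butyl({(2Z)-3-methyl-5-[(4R,5S)-2,2,5-trimethyl-5-(4-methylpent-3-en-1-yl)-1,3-dioxolan-4-yl]pent-2-en-1-yl}oxy)diphenylsilane | CC(C)=CCC[C@]1(C)OC(C)(C)O[C@@H]1CC/C(C)=C\CO[Si](c1ccccc1)(c1ccccc1)C(C)(C)C | intermediate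
16 | (2Z)-3-methyl-5-[(4R,5S)-2,2,5-trimethyl-5-(4-methylpent-3-en-1-yl)-1,3-dioxolan-4-yl]pent-2-en-1-ol | CC(C)=CCC[C@]1(C)OC(C)(C)O[C@@H]1CC/C(C)=C\CO | intermediate
17 | [(2R,3S)-3-methyl-3-{2-[(4R,5S)-2,2,5-trimethyl-5-(4-methylpent-3-en-1-yl)-1,3-dioxolan-4-yl]ethyl}oxiran-2-yl]methanol | CC(C)=CCC[C@]1(C)OC(C)(C)O[C@@H]1CC[C@]1(C)O[C@@H]1CO | intermediate
18 | (2S,3S)-3-methyl-3-{2-[(4R,5S)-2,2,5-trimethyl-5-(4-methylpent-3-en-1-yl)-1,3-dioxolan-4-yl]ethyl}oxirane-2-carbaldehyde (same geometry as 17) | CC(C)=CCC[C@]1(C)OC(C)(C)O[C@@H]1CC[C@]1(C)O[C@@H]1C=O | intermediate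
19 | cyclohexane-1,3-dione | O=C1CCCC(=O)C1 | starting material
20 | 2-({(2R,3S)-3-methyl-3-{2-[(4R,5S)-2,2,5-trimethyl-5-(4-methylpent-3-en-1-yl)-1,3-dioxolan-4-yl]ethyl}oxiran-2-yl}methylidene)cyclohexane-1,3-dione | CC(C)=CCC[C@]1(C)OC(C)(C)O[C@@H]1CC[C@]1(C)O[C@@H]1C=C1C(=O)CCCC1=O | intermediate
21 | 2-({(2R,3S)-3-methyl-3-{2-[(4R,5S)-2,2,5-trimethyl-5-(4-methylpent-3-en-1-yl)-1,3-dioxolan-4-yl]ethyl}oxiran-2-yl}methyl)cyclohexane-1,3-dione | CC(C)=CCC[C@]1(C)OC(C)(C)O[C@@H]1CC[C@]1(C)O[C@@H]1CC1C(=O)CCCC1=O | intermediate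
22 | (2S)-2-{(2S)-2-hydroxy-4-[(4R,5S)-2,2,5-trimethyl-5-(4-methylpent-3-en-1-yl)-1,3-dioxolan-4-yl]butan-2-yl}-2,3,6,7-tetrahydro-1-benzofuran-4(5H)-one | CC(C)=CCC[C@]1(C)OC(C)(C)O[C@@H]1CC[C@](C)(O)[C@@H]1CC2=C(CCCC2=O)O1 | intermediate
23 | dilithium alkoxide–enolate of 22 (C3′ alkoxide, C4–C5 enolate) | [Li+].[Li+].CC(C)=CCC[C@]1(C)OC(C)(C)O[C@@H]1CC[C@](C)([O-])[C@@H]1CC2=C(CCC=C2[O-])O1 | intermediate
24 | (2S,5R)-5-hydroxy-2-{(2S)-2-hydroxy-4-[(4R,5S)-2,2,5-trimethyl-5-(4-methylpent-3-en-1-yl)-1,3-dioxolan-4-yl]butan-2-yl}-2,3,6,7-tetrahydro-1-benzofuran-4(5H)-one | CC(C)=CCC[C@]1(C)OC(C)(C)O[C@@H]1CC[C@](C)(O)[C@@H]1CC2=C(CC[C@@H](O)C2=O)O1 | intermediate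
25 | CNP0125453.2, (2S,5R)-5-hydroxy-2-[(2S,5R,6S)-2,5,6-trihydroxy-6,10-dimethylundec-9-en-2-yl]-2,3,6,7-tetrahydro-1-benzofuran-4(5H)-one | CC(C)=CCC[C@](C)(O)[C@H](O)CC[C@](C)(O)[C@@H]1CC2=C(CC[C@@H](O)C2=O)O1 | target

**Step count and risks**

Total step count: 13. Longest linear sequence: 11 steps (nerol 4 to 25, steps 3–13); the sulcatone branch (steps 1–2) joins at step 6.

Steps most likely to fail:

Step 6 (Proposed new method). What may go wrong: slow or reversible ate-complex formation between the tertiary carbanion and the secondary α-oxygenated boronic ester, decomposition of the lithiated benzoate before borylation, or migration of a ring oxygen instead of carbon. The fallback sets out from 3 and 7 and uses known chemistry only. Benzoate 3 is lithiated as in step 6 and the organolithium 10 is trapped with aldehyde 7 (retention at C7′) to give the hydroxy benzoates F1 as a mixture of C6′ epimers. Dess–Martin oxidation gives the α-acyloxy ketone F2. Reduction with (S)-2-methyl-CBS-oxazaborolidine and BH3·SMe2, with the quaternary C7′ as the large group, should give the (6′R)-alcohol F3 under reagent control. LiAlH4 in warm THF removes the benzoate and gives diol 14, which comes back to the route and is ketalised to 15 under the conditions of step 7.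

Step 12. What may go wrong: poor or reversed facial selectivity in the reagent-controlled hydroxylation of a flat enolate far from any stereocentre, and competing γ-deprotonation. The fallback sets out from 22. Mn(OAc)3 in hot benzene acetoxylates the α′-position without stereocontrol and gives the acetate F6 as both C5 epimers. A lipase or esterase chosen for (5R)-selectivity (hydrolase class, buffer/MTBE) then hydrolyses only the (5R)-acetate, which returns to the route at 24; the (5S)-acetate is separated.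

Step 11. What may go wrong: amine-induced degradation of the epoxy aldehyde, double addition of the dione to the alkylidene intermediate, or 6-endo opening at the tertiary epoxide carbon if the medium turns acidic. The fallback sets out from 17. Tf2O and 2,6-lutidine at −78 °C give the epoxy triflate F4. Alkylation of lithiated 1,5-dimethoxycyclohexa-1,4-diene (tBuLi, THF, −78 °C) with F4 gives the bis(enol ether) F5, a masked C-alkylated dione. Brief hydrolysis with dilute HCl in THF unveils epoxy dione 21, and Et3N closes the ring, returning to the route at 22.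

Further compounds

F1 | step 6 | (2Z,7S)-1-[(tert-butyldiphenylsilyl)oxy]-6-hydroxy-3,7,11-trimethyldodeca-2,10-dien-7-yl 2,4,6-triisopropylbenzoate (both C6 epimers) | CC(C)=CCC[C@](C)(OC(=O)c1c(C(C)C)cc(C(C)C)cc1C(C)C)C(O)CC/C(C)=C\CO[Si](c1ccccc1)(c1ccccc1)C(C)(C)C
F2 | step 6 | (2Z,7S)-1-[(tert-butyldiphenylsilyl)oxy]-3,7,11-trimethyl-6-oxododeca-2,10-dien-7-yl 2,4,6-triisopropylbenzoate | CC(C)=CCC[C@](C)(OC(=O)c1c(C(C)C)cc(C(C)C)cc1C(C)C)C(=O)CC/C(C)=C\CO[Si](c1ccccc1)(c1ccccc1)C(C)(C)C
F3 | step 6 | (2Z,6R,7S)-1-[(tert-butyldiphenylsilyl)oxy]-6-hydroxy-3,7,11-trimethyldodeca-2,10-dien-7-yl 2,4,6-triisopropylbenzoate | CC(C)=CCC[C@](C)(OC(=O)c1c(C(C)C)cc(C(C)C)cc1C(C)C)[C@H](O)CC/C(C)=C\CO[Si](c1ccccc1)(c1ccccc1)C(C)(C)C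
F4 | step 11 | [(2R,3S)-3-methyl-3-{2-[(4R,5S)-2,2,5-trimethyl-5-(4-methylpent-3-en-1-yl)-1,3-dioxolan-4-yl]ethyl}oxiran-2-yl]methyl trifluoromethanesulfonate | CC(C)=CCC[C@]1(C)OC(C)(C)O[C@@H]1CC[C@]1(C)O[C@@H]1COS(=O)(=O)C(F)(F)F
F5 | step 11 | 6-({(2R,3S)-3-methyl-3-{2-[(4R,5S)-2,2,5-trimethyl-5-(4-methylpent-3-en-1-yl)-1,3-dioxolan-4-yl]ethyl}oxiran-2-yl}methyl)-1,5-dimethoxycyclohexa-1,4-diene | CC(C)=CCC[C@]1(C)OC(C)(C)O[C@@H]1CC[C@]1(C)O[C@@H]1CC1C(OC)=CCC=C1OC
F6 | step 12 | (2S)-2-{(2S)-2-hydroxy-4-[(4R,5S)-2,2,5-trimethyl-5-(4-methylpent-3-en-1-yl)-1,3-dioxolan-4-yl]butan-2-yl}-4-oxo-2,3,4,5,6,7-hexahydro-1-benzofuran-5-yl acetate (both C5 epimers) | CC(C)=CCC[C@]1(C)OC(C)(C)O[C@@H]1CC[C@](C)(O)[C@@H]1CC2=C(CCC(OC(C)=O)C2=O)O1
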